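**Plan**

1. Retrosynthesis: functional-group changes take the acid back to bicyclic alcohol 21 (C18 as CH2OSi, an added 3β-OH, O15 silylated). The decalin is then cut at C4–C5 and C9–C10 in one stroke to open-chain epoxide 19, and the chain at C6–C7 (allyl sulfone alkylation) and C8=C9 (Wittig).
2. Enabling feature: ring A (C1–C5, C10) and ring B (C5–C10) share C5–C10, and the two ring bonds cut are those of a head-to-tail 1,5-diene. Quaternary C4 with its oxygenated carbon C18 maps onto the C3–C4 epoxide of an E allylic alcohol (start of the cascade). The C8(17) methylene next to C9–H maps onto an allylsilane with silicon on C17 (end of the cascade), as in the copalyl-type cyclization of labdane biosynthesis.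
3. Forward: (S)-citronellol gives the C7–C15 allylsilane bromide 11 and geranyl bromide gives the C18–C6 sulfone 14. They are joined, desulfonylated and epoxidised; step 13 then closes ring A (C4–C5) and ring B (C9–C10) in one operation, and no ring is formed before or after it.
4. Stereochemistry: C13 comes from the chiral pool and C3/C4 of the epoxide from Sharpless epoxidation. C4 (by inversion), C5, C10 and C9 are relayed from the epoxide configuration and the alkene geometries through the chair–chair fold. The C3 oxygen is a helper and is removed by Barton–McCombie deoxygenation.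
5. End game: desilylation, acetylation of O15, oxidation of C18 to the acid.

Key step: step 13

Assumption: labdane numbering is used throughout; in the target the carboxyl carbon is the equatorial 4α substituent (C18), trans to the C10 methyl group (C20), and the C4 methyl group (C19) is axial, i.e. the target is (13S)-15-acetoxylabd-8(17)-en-18-oic acid.

**Route**

Step 1
Reactants: 1 (S)-citronellol
Product: 2 tert-butyl{[(3S)-3,7-dimethyloct-6-en-1-yl]oxy}diphenylsilane
Conditions: TBDPSCl, imidazole, DMF, rt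
Reagents that add atoms: tert-butyl(chloro)diphenylsilane, CC(C)(C)[Si](Cl)(c1ccccc1)c1ccccc1
Why: Imidazole-promoted silyl ether formation protects O15 through the hydride and organolithium steps, and the C13 stereocentre is taken unchanged from the chiral pool.

Step 2
Reactants: 2 tert-butyl{[(3S)-3,7-dimethyloct-6-en-1-yl]oxy}diphenylsilane
Product: 4 (4S)-6-(tert-butyldiphenylsilyloxy)-4-methylhexanal, via ozonide 3 (not isolated)
Conditions: O3, CH2Cl2, −78 °C; then PPh3, −78 °C to rt
Reagents that add atoms: ozone, [O-][O+]=O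
Why: Ozonolysis with reductive work-up cleaves the only alkene to the aldehyde whose carbonyl carbon becomes C9, without touching C13.

Step 3
Reactants: 5 ethyl (triphenylphosphoranylidene)acetate; 6 (iodomethyl)trimethylsilane
Product: 8 ethyl 2-(triphenylphosphoranylidene)-3-(trimethylsilyl)propanoate, via phosphonium iodide 7 (not isolated)
Conditions: PhMe, 90 °C; then NaOH (aq), CH2Cl2
Reagents that add atoms: none
Why: C-alkylation of the stabilised ylide by the primary α-silyl iodide (ylide alkylation) gives the phosphonium salt, which base returns to the α-substituted stabilised ylide.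

Step 4
Reactants: 4 (4S)-6-(tert-butyldiphenylsilyloxy)-4-methylhexanal; 8 ethyl 2-(triphenylphosphoranylidene)-3-(trimethylsilyl)propanoate
Product: 9 ethyl (2Z,6S)-8-(tert-butyldiphenylsilyloxy)-6-methyl-2-[(trimethylsilyl)methyl]oct-2-enoate
Conditions: PhMe, 90 °C
Reagents that add atoms: none
Why: Wittig olefination with an α-substituted stabilised ylide should place the ester trans to the C11 chain, so the CH2SiMe3 group (C17) ends cis to C11, the geometry that later sets C9.

Step 5
Reactants: 9 ethyl (2Z,6S)-8-(tert-butyldiphenylsilyloxy)-6-methyl-2-[(trimethylsilyl)methyl]oct-2-enoate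
Product: 10 (2Z,6S)-8-(tert-butyldiphenylsilyloxy)-6-methyl-2-[(trimethylsilyl)methyl]oct-2-en-1-ol
Conditions: i-Bu2AlH, CH2Cl2, −78 °C
Reagents that add atoms: none
Why: 1,2-Reduction of the conjugated ester by the aluminium hydride gives the allylic alcohol (C7) without touching the allylsilane, the silyl ether or the alkene geometry.

Step 6
Reactants: 10 (2Z,6S)-8-(tert-butyldiphenylsilyloxy)-6-methyl-2-[(trimethylsilyl)methyl]oct-2-en-1-ol
Product: 11 {[(3S,6E)-8-bromo-3-methyl-7-[(trimethylsilyl)methyl]oct-6-en-1-yl]oxy}(tert-butyl)diphenylsilane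
Conditions: CBr4, PPh3, CH2Cl2, 0 °C
Reagents that add atoms: tetrabromomethane, BrC(Br)(Br)Br
Why: Appel bromination converts the primary allylic alcohol to the bromide by SN2 under neutral conditions, so neither allylic shift nor protodesilylation is expected (the descriptor changes to E by the sequence rule only).

Step 7
Reactants: 12 geranyl bromide
Product: 13 geranyl phenyl sulfone, {[(2E)-3,7-dimethylocta-2,6-dien-1-yl]sulfonyl}benzene
Conditions: PhSO2Na, DMF, rt
Reagents that add atoms: sodium benzenesulfinate, [Na+].[O-]S(=O)c1ccccc1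
Why: S-alkylation of the sulfinate by the primary allylic bromide (SN2) gives the allylic sulfone with the E alkene unchanged.

Step 8
Reactants: 13 geranyl phenyl sulfone
Product: 14 (2E,6E)-2,6-dimethyl-8-(phenylsulfonyl)octa-2,6-dien-1-ol
Conditions: SeO2 (cat.), t-BuOOH, salicylic acid (cat.), CH2Cl2, rt
Reagents that add atoms: tert-butyl hydroperoxide, CC(C)(C)OO
Why: SeO2-catalysed allylic oxidation (ene reaction then [2,3]-shift) attacks the E methyl group of the terminal alkene, the alkene next to the sulfone being deactivated, and gives the E allylic alcohol whose CH2OH becomes C18.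

Step 9
Reactants: 14 (2E,6E)-2,6-dimethyl-8-(phenylsulfonyl)octa-2,6-dien-1-ol; 11 {[(3S,6E)-8-bromo-3-methyl-7-[(trimethylsilyl)methyl]oct-6-en-1-yl]oxy}(tert-butyl)diphenylsilane
Product: 16 (2E,6E,10Z,14S)-16-(tert-butyldiphenylsilyloxy)-2,6,14-trimethyl-8-(phenylsulfonyl)-10-[(trimethylsilyl)methyl]hexadeca-2,6,10-trien-1-ol (both C8 epimers), via dilithio sulfone 15 (not isolated)
Conditions: 14, n-BuLi (2 equiv), THF/HMPA, −78 °C; then 11, −78 to −20 °C
Reagents that add atoms: none
Why: Alkylation of the α-sulfonyl allyl anion at its α carbon by the primary allylic bromide (SN2, the alkoxide being far less nucleophilic) forms the C6–C7 bond, and the sulfone-bearing carbon is only a passing stereocentre.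

Step 10
Reactants: 16 (2E,6E,10Z,14S)-16-(tert-butyldiphenylsilyloxy)-2,6,14-trimethyl-8-(phenylsulfonyl)-10-[(trimethylsilyl)methyl]hexadeca-2,6,10-trien-1-ol
Product: 17 (2E,6E,10Z,14S)-16-(tert-butyldiphenylsilyloxy)-2,6,14-trimethyl-10-[(trimethylsilyl)methyl]hexadeca-2,6,10-trien-1-ol
Conditions: PdCl2(dppp) (cat.), LiEt3BH, THF, 0 °C
Reagents that add atoms: none
Why: Zerovalent palladium ionises the allylic sulfone to a π-allyl complex and hydride is delivered to the less substituted terminus (palladium-catalysed reductive desulfonylation), which should keep the position and E geometry of the 5(10)-alkene.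

Step 11
Reactants: 17 (2E,6E,10Z,14S)-16-(tert-butyldiphenylsilyloxy)-2,6,14-trimethyl-10-[(trimethylsilyl)methyl]hexadeca-2,6,10-trien-1-ol
Product: 18 [(2S,3S)-3-{(3E,7Z,11S)-13-(tert-butyldiphenylsilyloxy)-3,11-dimethyl-7-[(trimethylsilyl)methyl]trideca-3,7-dien-1-yl}-2-methyloxiran-2-yl]methanol
Conditions: Ti(OiPr)4 (cat.), L-(+)-diethyl tartrate (cat.), t-BuOOH, 4 Å molecular sieves, CH2Cl2, −20 °C
Reagents that add atoms: tert-butyl hydroperoxide, CC(C)(C)OO
Why: Sharpless asymmetric epoxidation reacts only at the allylic alcohol and, with L-(+)-diethyl tartrate, should deliver oxygen to the face that gives the (2S,3S) epoxide, i.e. 3S and 4S in labdane numbering (reagent control).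

Step 12
Reactants: 18 [(2S,3S)-3-{(3E,7Z,11S)-13-(tert-butyldiphenylsilyloxy)-3,11-dimethyl-7-[(trimethylsilyl)methyl]trideca-3,7-dien-1-yl}-2-methyloxiran-2-yl]methanol
Product: 19 tert-butyldimethylsilyl ether of 18
Conditions: TBSCl, imidazole, CH2Cl2, 0 °C to rt
Reagents that add atoms: tert-butyl(chloro)dimethylsilane, CC(C)(C)[Si](C)(C)Cl
Why: Silyl ether formation masks the primary hydroxyl so that it cannot quench the Lewis acid or open the epoxide in the next step.

Step 13
Reactants: 19 tert-butyldimethylsilyl ether of 18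
Product: 21 (13S)-18-(tert-butyldimethylsilyloxy)-15-(tert-butyldiphenylsilyloxy)labd-8(17)-en-3β-ol, via monocyclic C10 cation 20 (not isolated)
Conditions: MeAlCl2 (2 equiv), CH2Cl2, −78 °C; then H2O
Reagents that add atoms: none
Why: MeAlCl2 binds the epoxide oxygen, C5 of the 5(10)-alkene attacks C4 from the back as the C4–O bond breaks, the C10 tertiary cation is taken by C9 of the allylsilane, and the β-silyl cation at C8 loses Me3Si to leave the 8(17)-methylene. The closest known reaction type is the Lewis-acid epoxy-polyene cyclization with allylsilane termination used for 3-hydroxylabd-8(17)-enes, itself a copy of the copalyl-type cyclization of labdane biosynthesis. Ring A closes by 6-endo attack of the trisubstituted alkene on the epoxide carbon (anti opening, chair) and ring B by 6-endo-trig attack of the allylsilane on C10 (second chair). C3 keeps the S configuration of the epoxide (3β-OH, equatorial) and C4 is set by inversion, so the E substituent CH2OTBS becomes equatorial (C18, 4α) and the methyl axial. C5 and C10 follow from the E geometry of the 5(10)-alkene in the chair–chair fold (trans fusion, 10β-methyl), and C9 from the allylsilane geometry, which puts C11 equatorial (9α-H). The step needs C4–O rather than C3–O cleavage (C4 is tertiary), capture of the C10 cation by carbon rather than by O3 (the allylsilane is the most nucleophilic alkene present), and a regiospecific exocyclic alkene (secured by loss of silicon instead of a proton).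

Step 14
Reactants: 21 (13S)-18-(tert-butyldimethylsilyloxy)-15-(tert-butyldiphenylsilyloxy)labd-8(17)-en-3β-ol
Product: 22 3-O-(phenoxythiocarbonyl) derivative of 21
Conditions: PhOC(S)Cl, pyridine, DMAP (cat.), CH2Cl2, rt
Reagents that add atoms: O-phenyl carbonochloridothioate, S=C(Cl)Oc1ccccc1
Why: Acylation of the equatorial secondary alcohol gives the Barton–McCombie substrate under a base too weak to cause silyl migration from O18.

Step 15
Reactants: 22 3-O-(phenoxythiocarbonyl) derivative of 21
Product: 23 (13S)-18-(tert-butyldimethylsilyloxy)-15-(tert-butyldiphenylsilyloxy)labd-8(17)-ene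
Conditions: Bu3SnH, AIBN (cat.), PhMe, 100 °C
Reagents that add atoms: none
Why: Barton–McCombie deoxygenation removes the helper oxygen: the stannyl radical adds to C=S, the C3–O bond fragments and the secondary C3 radical is reduced, the 8(17)-alkene being too remote for cyclisation.

Step 16
Reactants: 23 (13S)-18-(tert-butyldimethylsilyloxy)-15-(tert-butyldiphenylsilyloxy)labd-8(17)-ene
Product: 24 (13S)-labd-8(17)-ene-15,18-diol
Conditions: Bu4NF, THF, rt to 40 °C
Reagents that add atoms: none
Why: Fluoride cleaves both silyl ethers (Si–F bond formation) and leaves the exocyclic alkene untouched.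

Step 17
Reactants: 24 (13S)-labd-8(17)-ene-15,18-diol
Product: 25 (13S)-18-hydroxylabd-8(17)-en-15-yl acetate
Conditions: Ac2O (1 equiv), pyridine, CH2Cl2, −20 to 0 °C
Reagents that add atoms: acetic anhydride, CC(=O)OC(C)=O
Why: Acylation should be faster at the unhindered primary C15 hydroxyl than at the neopentylic C18 hydroxyl on quaternary C4, so one equivalent of anhydride at low temperature should give the 15-monoacetate.

Step 18
Reactants: 25 (13S)-18-hydroxylabd-8(17)-en-15-yl acetate
Product: 27 (13S)-15-acetoxylabd-8(17)-en-18-oic acid (target), via aldehyde 26 (not isolated)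
Conditions: Dess–Martin periodinane, CH2Cl2, rt; then NaClO2, NaH2PO4, 2-methyl-2-butene, t-BuOH/H2O, rt
Reagents that add atoms: sodium chlorite, [Na+].[O-]Cl=O
Why: Dess–Martin oxidation to the aldehyde followed by Pinnick oxidation, with 2-methyl-2-butene taking up HOCl to protect the 8(17)-alkene, gives the acid; C4 is quaternary, so nothing can epimerise.

**Compound list**

1 | (S)-citronellol, (3S)-3,7-dimethyloct-6-en-1-ol | OCC[C@@H](C)CCC=C(C)C | starting material
2 | tert-butyl{[(3S)-3,7-dimethyloct-6-en-1-yl]oxy}diphenylsilane | CC(C)=CCC[C@H](C)CCO[Si](c1ccccc1)(c1ccccc1)C(C)(C)C | intermediate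
3 | ozonide of 2, 5-[(3S)-5-(tert-butyldiphenylsilyloxy)-3-methylpentyl]-3,3-dimethyl-1,2,4-trioxolane (C5 epimers) | CC1(C)OOC(CC[C@H](C)CCO[Si](c2ccccc2)(c2ccccc2)C(C)(C)C)O1 | intermediate
4 | (4S)-6-(tert-butyldiphenylsilyloxy)-4-methylhexanal | O=CCC[C@H](C)CCO[Si](c1ccccc1)(c1ccccc1)C(C)(C)C | intermediate
5 | ethyl (triphenylphosphoranylidene)acetate | CCOC(=O)C=P(c1ccccc1)(c1ccccc1)c1ccccc1 | starting material
6 | (iodomethyl)trimethylsilane | C[Si](C)(C)CI | starting material
7 | [1-ethoxy-1-oxo-3-(trimethylsilyl)propan-2-yl]triphenylphosphonium iodide | CCOC(=O)C(C[Si](C)(C)C)[P+](c1ccccc1)(c1ccccc1)c1ccccc1.[I-] | intermediate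
8 | ethyl 2-(triphenylphosphoranylidene)-3-(trimethylsilyl)propanoate | CCOC(=O)C(C[Si](C)(C)C)=P(c1ccccc1)(c1ccccc1)c1ccccc1 | intermediate
9 | ethyl (2Z,6S)-8-(tert-butyldiphenylsilyloxy)-6-methyl-2-[(trimethylsilyl)methyl]oct-2-enoate | CCOC(=O)/C(C[Si](C)(C)C)=C/CC[C@H](C)CCO[Si](c1ccccc1)(c1ccccc1)C(C)(C)C | intermediate
10 | (2Z,6S)-8-(tert-butyldiphenylsilyloxy)-6-methyl-2-[(trimethylsilyl)methyl]oct-2-en-1-ol | OC/C(C[Si](C)(C)C)=C/CC[C@H](C)CCO[Si](c1ccccc1)(c1ccccc1)C(C)(C)C | intermediate
11 | {[(3S,6E)-8-bromo-3-methyl-7-[(trimethylsilyl)methyl]oct-6-en-1-yl]oxy}(tert-butyl)diphenylsilane | BrC/C(C[Si](C)(C)C)=C/CC[C@H](C)CCO[Si](c1ccccc1)(c1ccccc1)C(C)(C)C | intermediate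
12 | geranyl bromide, (2E)-1-bromo-3,7-dimethylocta-2,6-diene | CC(C)=CCC/C(C)=C/CBr | starting material
13 | geranyl phenyl sulfone, {[(2E)-3,7-dimethylocta-2,6-dien-1-yl]sulfonyl}benzene | CC(C)=CCC/C(C)=C/CS(=O)(=O)c1ccccc1 | intermediate
14 | (2E,6E)-2,6-dimethyl-8-(phenylsulfonyl)octa-2,6-dien-1-ol | OC/C(C)=C/CC/C(C)=C/CS(=O)(=O)c1ccccc1 | intermediate
15 | O,C8-dilithio derivative of 14 | [Li]OC/C(C)=C/CC/C(C)=C/C([Li])S(=O)(=O)c1ccccc1 | intermediate
16 | (2E,6E,10Z,14S)-16-(tert-butyldiphenylsilyloxy)-2,6,14-trimethyl-8-(phenylsulfonyl)-10-[(trimethylsilyl)methyl]hexadeca-2,6,10-trien-1-ol (both C8 epimers) | OC/C(C)=C/CC/C(C)=C/C(C/C(C[Si](C)(C)C)=C/CC[C@H](C)CCO[Si](c1ccccc1)(c1ccccc1)C(C)(C)C)S(=O)(=O)c1ccccc1 | intermediate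
17 | (2E,6E,10Z,14S)-16-(tert-butyldiphenylsilyloxy)-2,6,14-trimethyl-10-[(trimethylsilyl)methyl]hexadeca-2,6,10-trien-1-ol | OC/C(C)=C/CC/C(C)=C/CC/C(C[Si](C)(C)C)=C/CC[C@H](C)CCO[Si](c1ccccc1)(c1ccccc1)C(C)(C)C | intermediate
18 | [(2S,3S)-3-{(3E,7Z,11S)-13-(tert-butyldiphenylsilyloxy)-3,11-dimethyl-7-[(trimethylsilyl)methyl]trideca-3,7-dien-1-yl}-2-methyloxiran-2-yl]methanol | OC[C@]1(C)O[C@H]1CC/C(C)=C/CC/C(C[Si](C)(C)C)=C/CC[C@H](C)CCO[Si](c1ccccc1)(c1ccccc1)C(C)(C)C | intermediate
19 | tert-butyldimethylsilyl ether of 18 | CC(C)(C)[Si](C)(C)OC[C@]1(C)O[C@H]1CC/C(C)=C/CC/C(C[Si](C)(C)C)=C/CC[C@H](C)CCO[Si](c1ccccc1)(c1ccccc1)C(C)(C)C | intermediate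
20 | monocyclic C10 carbocation with ring A closed and O3 bound as the aluminate | C[C+]1CC[C@H](O[Al-](C)(Cl)Cl)[C@@](C)(CO[Si](C)(C)C(C)(C)C)[C@@H]1CC/C(C[Si](C)(C)C)=C/CC[C@H](C)CCO[Si](c1ccccc1)(c1ccccc1)C(C)(C)C | intermediate
21 | (13S)-18-(tert-butyldimethylsilyloxy)-15-(tert-butyldiphenylsilyloxy)labd-8(17)-en-3β-ol | C=C1CC[C@@H]2[C@](C)(CC[C@H](O)[C@@]2(C)CO[Si](C)(C)C(C)(C)C)[C@H]1CC[C@H](C)CCO[Si](c1ccccc1)(c1ccccc1)C(C)(C)C | intermediate
22 | 3-O-(phenoxythiocarbonyl) derivative of 21 | C=C1CC[C@@H]2[C@](C)(CC[C@H](OC(=S)Oc3ccccc3)[C@@]2(C)CO[Si](C)(C)C(C)(C)C)[C@H]1CC[C@H](C)CCO[Si](c1ccccc1)(c1ccccc1)C(C)(C)C | intermediate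
23 | (13S)-18-(tert-butyldimethylsilyloxy)-15-(tert-butyldiphenylsilyloxy)labd-8(17)-ene | C=C1CC[C@@H]2[C@](C)(CCC[C@@]2(C)CO[Si](C)(C)C(C)(C)C)[C@H]1CC[C@H](C)CCO[Si](c1ccccc1)(c1ccccc1)C(C)(C)C | intermediate
24 | (13S)-labd-8(17)-ene-15,18-diol | C=C1CC[C@@H]2[C@](C)(CCC[C@@]2(C)CO)[C@H]1CC[C@H](C)CCO | intermediate
25 | (13S)-18-hydroxylabd-8(17)-en-15-yl acetate | C=C1CC[C@@H]2[C@](C)(CCC[C@@]2(C)CO)[C@H]1CC[C@H](C)CCOC(C)=O | intermediate
26 | (13S)-18-oxolabd-8(17)-en-15-yl acetate | C=C1CC[C@@H]2[C@](C)(CCC[C@@]2(C)C=O)[C@H]1CC[C@H](C)CCOC(C)=O | intermediate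
27 | (13S)-15-acetoxylabd-8(17)-en-18-oic acid, (1R,4aR,5S,8aR)-5-[(3S)-5-acetoxy-3-methylpentyl]-1,4a-dimethyl-6-methylidenedecahydronaphthalene-1-carboxylic acid | C=C1CC[C@@H]2[C@](C)(CCC[C@@]2(C)C(=O)O)[C@H]1CC[C@H](C)CCOC(C)=O | target

Total step count: 18. Longest linear sequence: 15 steps (steps 1, 2, 4, 5, 6 and 9 to 18).

**Steps most likely to fail**

Step 13. The cationic cascade may be diverted: the silyloxymethyl group slows ionisation at C4, so a hydride shift in the activated epoxide, capture of the C10 cation by O3, or protodesilylation of the allylsilane may outrun closure of ring B. The fallback replaces the cationic cascade by a radical one on the silicon-free analogue. It sets out from 2 and 14 and comes back at 21.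
- Silyl ether 2 would be oxidised at its E methyl group (SeO2, t-BuOOH) to allylic alcohol F1.
- F1 would be converted into bromide F2 (CBr4, PPh3) and used to alkylate dilithio sulfone 15 (from 14) to give sulfone F3.
- PdCl2(dppp)/LiEt3BH would give trienol F4, Sharpless epoxidation with L-(+)-diethyl tartrate epoxy alcohol F5, and TBSCl/imidazole silyl ether F6.
- Cp2TiCl (from Cp2TiCl2 and Mn dust, THF) would open the epoxide homolytically to the C4 radical. This closes rings A and B by two 6-endo additions, and the C8 radical ends by hydrogen loss from C17 to trivalent titanium, giving 21 directly.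
- In this mode C4 is a planar radical and is no longer fixed by the epoxide geometry. Its configuration would rest on the preference of the larger CH2OTBS group for the equatorial site, and any C4 epimer would have to be removed at 21.

Step 4. Olefination by the hindered α-branched ylide may be slow with the enolisable aldehyde, and the alkene geometry may be eroded. The fallback builds the alkene by alkyne hydroalumination and cross-coupling instead of carbonyl olefination. It sets out from 4 and comes back at 10, so steps 3 to 5 are by-passed.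
- Aldehyde 4 would be homologated (Ohira–Bestmann reagent, K2CO3, MeOH) to alkyne F7.
- Lithiation (n-BuLi) and addition to paraformaldehyde would give propargylic alcohol F8.
- Trans-hydroalumination with aluminium placed at C2 (LiAlH4, AlCl3) and iodination (I2) would give (Z)-2-iodoallylic alcohol F9, with iodine cis to the C11 chain.
- Kumada coupling with Me3SiCH2MgCl and Pd(PPh3)4 (cat.) should then give 10 with retention of geometry.

Step 17. The acylation may not discriminate enough between the two primary hydroxyl groups, leading to over-acylation at O18. The fallback differentiates the oxygens by their silyl groups instead of by rate. It sets out from 23 and comes back at 27.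
- HF·pyridine (THF/pyridine, 0 °C) should cleave only the tert-butyldimethylsilyl ether of 23 to give alcohol F10.
- Dess–Martin oxidation would give aldehyde F11 and Pinnick oxidation acid F12.
- Bu4NF would give hydroxy acid F13, and Ac2O/pyridine should then acetylate O15 to give 27.

**Further compounds**

F1 | step 13 | (2E,6S)-8-(tert-butyldiphenylsilyloxy)-2,6-dimethyloct-2-en-1-ol | OC/C(C)=C/CC[C@H](C)CCO[Si](c1ccccc1)(c1ccccc1)C(C)(C)C
F2 | step 13 | {[(3S,6E)-8-bromo-3,7-dimethyloct-6-en-1-yl]oxy}(tert-butyl)diphenylsilane | BrC/C(C)=C/CC[C@H](C)CCO[Si](c1ccccc1)(c1ccccc1)C(C)(C)C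
F3 | step 13 | (2E,6E,10E,14S)-16-(tert-butyldiphenylsilyloxy)-2,6,10,14-tetramethyl-8-(phenylsulfonyl)hexadeca-2,6,10-trien-1-ol (both C8 epimers) | OC/C(C)=C/CC/C(C)=C/C(C/C(C)=C/CC[C@H](C)CCO[Si](c1ccccc1)(c1ccccc1)C(C)(C)C)S(=O)(=O)c1ccccc1
F4 | step 13 | (2E,6E,10E,14S)-16-(tert-butyldiphenylsilyloxy)-2,6,10,14-tetramethylhexadeca-2,6,10-trien-1-ol | OC/C(C)=C/CC/C(C)=C/CC/C(C)=C/CC[C@H](C)CCO[Si](c1ccccc1)(c1ccccc1)C(C)(C)C
F5 | step 13 | [(2S,3S)-3-{(3E,7E,11S)-13-(tert-butyldiphenylsilyloxy)-3,7,11-trimethyltrideca-3,7-dien-1-yl}-2-methyloxiran-2-yl]methanol | OC[C@]1(C)O[C@H]1CC/C(C)=C/CC/C(C)=C/CC[C@H](C)CCO[Si](c1ccccc1)(c1ccccc1)C(C)(C)C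
F6 | step 13 | tert-butyldimethylsilyl ether of F5 | CC(C)(C)[Si](C)(C)OC[C@]1(C)O[C@H]1CC/C(C)=C/CC/C(C)=C/CC[C@H](C)CCO[Si](c1ccccc1)(c1ccccc1)C(C)(C)C
F7 | step 4 | tert-butyl{[(3S)-3-methylhept-6-yn-1-yl]oxy}diphenylsilane | C#CCC[C@H](C)CCO[Si](c1ccccc1)(c1ccccc1)C(C)(C)C
F8 | step 4 | (6S)-8-(tert-butyldiphenylsilyloxy)-6-methyloct-2-yn-1-ol | OCC#CCC[C@H](C)CCO[Si](c1ccccc1)(c1ccccc1)C(C)(C)C
F9 | step 4 | (2Z,6S)-8-(tert-butyldiphenylsilyloxy)-2-iodo-6-methyloct-2-en-1-ol | OC/C(I)=C/CC[C@H](C)CCO[Si](c1ccccc1)(c1ccccc1)C(C)(C)C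
F10 | step 17 | (13S)-15-(tert-butyldiphenylsilyloxy)labd-8(17)-en-18-ol | C=C1CC[C@@H]2[C@](C)(CCC[C@@]2(C)CO)[C@H]1CC[C@H](C)CCO[Si](c1ccccc1)(c1ccccc1)C(C)(C)C
F11 | step 17 | (13S)-15-(tert-butyldiphenylsilyloxy)labd-8(17)-en-18-al | C=C1CC[C@@H]2[C@](C)(CCC[C@@]2(C)C=O)[C@H]1CC[C@H](C)CCO[Si](c1ccccc1)(c1ccccc1)C(C)(C)C
F12 | step 17 | (13S)-15-(tert-butyldiphenylsilyloxy)labd-8(17)-en-18-oic acid | C=C1CC[C@@H]2[C@](C)(CCC[C@@]2(C)C(=O)O)[C@H]1CC[C@H](C)CCO[Si](c1ccccc1)(c1ccccc1)C(C)(C)C
F13 | step 17 | (13S)-15-hydroxylabd-8(17)-en-18-oic acid | C=C1CC[C@@H]2[C@](C)(CCC[C@@]2(C)C(=O)O)[C@H]1CC[C@H](C)CCO
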